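**Plan**

Numbering: bicycle C1 (ketal carbon), O2, C3, C4, C5, C6, C7, O8; C3' is the carboxyl carbon on C3; side chain C1'–C6'.
Retrosynthesis: the C3 carboxyl goes back to CH2OH and the C4 carboxyl to a spiro enediol lactone (C–C cleavage by peroxide); the ketal is moved from O8 to O3'; then C4–C5 is cut (ring-closing vinylogous aldol), then the C1 ketal, C5–C6 (Michael) and C1–C7 (Weinreb).
Enabling feature: C4, with its oxygen O4, its carboxyl and the O2-bearing C3, is C4 of D-isoascorbic acid (lactone oxygen = O4, enediol carbon = latent CO2H, 5,6-diol = O2/O3'); a C1 ketal on that diol holds the C5 α-keto ester, three carbons from C1, over C4.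
Forward: side-chain ester (Claisen) → vinyl ketone → Michael adduct → dioxolane with isoascorbic acid → oxepane closure C4–C5 (8,9-dioxabicyclo[4.2.1]nonane) → acid shifts the ketal to the dioxane/oxolane pair of the target → oxalyl unit excised → C3' oxidised.
Stereochemistry: C5' from oxazolidinone alkylation; (E)-alkene from the chair Claisen; C3 from C5 of D-isoascorbic acid; C4 and C5 from the key step, relayed from C3 through the dioxolane; C1 follows from the bicyclic ketal.

Key step: step 13

Remark: 19, 20 and 21 are carried as the pair of epimers at the ketal carbon C1; only the epimer with the keto-ester arm syn to the furanone can react in step 13.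

**Route**

Step 1
Reactants: 1 (4R)-4-benzyl-3-propanoyl-1,3-oxazolidin-2-one; 2 benzyl bromide
Product: 3 (4R)-4-benzyl-3-[(2S)-2-methyl-3-phenylpropanoyl]-1,3-oxazolidin-2-one
Conditions: NaN(SiMe3)2, THF, −78 °C; then 2, −78 → −40 °C
Reagents that add atoms: none
Why: Alkylation of the chelated (Z)-sodium enolate of the N-acyl oxazolidinone (Evans alkylation) should take benzyl bromide on the face opposite the auxiliary benzyl group, which sets the (S) centre that becomes C5'.

Step 2
Reactants: 3 (4R)-4-benzyl-3-[(2S)-2-methyl-3-phenylpropanoyl]-1,3-oxazolidin-2-one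
Product: 4 (2S)-2-methyl-3-phenylpropan-1-ol
Conditions: LiBH4, THF, 0 °C
Reagents that add atoms: none
Why: Reductive cleavage of the imide (hydride attack on the exocyclic carbonyl) should release the primary alcohol without touching the new stereocentre.

Step 3
Reactants: 4 (2S)-2-methyl-3-phenylpropan-1-ol
Product: 5 (2S)-2-methyl-3-phenylpropanal
Conditions: TEMPO (cat.), PhI(OAc)2, CH2Cl2, rt
Reagents that add atoms: none
Why: Oxoammonium (TEMPO) oxidation of a primary alcohol stops at the aldehyde under non-basic conditions, so the α-stereocentre should not epimerise.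

Step 4
Reactants: 5 (2S)-2-methyl-3-phenylpropanal; 6 prop-1-en-2-ylmagnesium bromide CH2=C(CH3)MgBr
Product: 7 (4S)-2,4-dimethyl-5-phenylpent-1-en-3-ol (both carbinol epimers)
Conditions: THF, −78 → 0 °C; aq. NH4Cl
Reagents that add atoms: none
Why: Grignard 1,2-addition gives the 2-methyl allylic alcohol; the new carbinol centre is destroyed in step 5, so both epimers serve.

Step 5
Reactants: 7 (4S)-2,4-dimethyl-5-phenylpent-1-en-3-ol; 8 triethyl orthoacetate
Product: 10 ethyl (4E,6S)-4,6-dimethyl-7-phenylhept-4-enoate, via ketene acetal 9 (not isolated)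
Conditions: 8 (excess), EtCO2H (cat.), 140 °C, EtOH distilled off
Reagents that add atoms: none
Why: Johnson–Claisen rearrangement through a chair transition state with the branched substituent equatorial should give the (E)-trisubstituted alkene and add the two carbons that become C1' and C1.

Step 6
Reactants: 10 ethyl (4E,6S)-4,6-dimethyl-7-phenylhept-4-enoate
Product: 11 (4E,6S)-N-methoxy-N,4,6-trimethyl-7-phenylhept-4-enamide
Conditions: MeNH(OMe)·HCl, iPrMgCl, THF, −20 → 0 °C
Reagents that add atoms: N,O-dimethylhydroxylamine hydrochloride, CNOC.Cl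
Why: Aminolysis of the ester by the chloromagnesium amide gives the Weinreb amide needed for a single-addition ketone synthesis.

Step 7
Reactants: 11 (4E,6S)-N-methoxy-N,4,6-trimethyl-7-phenylhept-4-enamide; 12 ethenylmagnesium bromide CH2=CHMgBr
Product: 13 (6E,8S)-6,8-dimethyl-9-phenylnona-1,6-dien-3-one
Conditions: THF, −78 → 0 °C; inverse quench into cold 1 M HCl
Reagents that add atoms: none
Why: Weinreb ketone synthesis: the chelated tetrahedral intermediate should hold until the acidic quench, so one vinyl group adds and the vinyl ketone (C1 carbonyl with C7=C6) results.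

Step 8
Reactants: 14 1,3-dithiane-2-carboxylic acid
Product: 15 tert-butyl 1,3-dithiane-2-carboxylate
Conditions: Boc2O, DMAP (cat.), tBuOH/THF, rt
Reagents that add atoms: di-tert-butyl dicarbonate, CC(C)(C)OC(=O)OC(=O)OC(C)(C)C
Why: Esterification through the mixed carbonic anhydride gives the tert-butyl ester under non-acidic conditions that leave the dithioacetal intact.

Step 9
Reactants: 13 (6E,8S)-6,8-dimethyl-9-phenylnona-1,6-dien-3-one; 15 tert-butyl 1,3-dithiane-2-carboxylate
Product: 16 tert-butyl 2-[(6E,8S)-6,8-dimethyl-3-oxo-9-phenylnon-6-en-1-yl]-1,3-dithiane-2-carboxylate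
Conditions: KOtBu (10 mol %), THF, 0 °C
Reagents that add atoms: none
Why: Michael addition of the dithiane-stabilised ester anion (acyl anion equivalent, Corey–Seebach umpolung) to the vinyl ketone forms C5–C6 and delivers C5 as a masked α-keto ester.

Step 10
Reactants: 16 tert-butyl 2-[(6E,8S)-6,8-dimethyl-3-oxo-9-phenylnon-6-en-1-yl]-1,3-dithiane-2-carboxylate; 17 D-isoascorbic acid
Product: 19 5,6-O-alkylidene-D-isoascorbic acid (dioxolane on C1; both ketal epimers), via dimethyl ketal 18 (not isolated)
Conditions: HC(OMe)3, MeOH, TsOH (cat.), rt; then 17, DMF, TsOH (cat.), 40 °C, reduced pressure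
Reagents that add atoms: trimethyl orthoformate, COC(OC)OC (its methoxy groups are carried by 18 only)
Why: Acid-catalysed transketalisation (dioxolane formation on the 5,6-diol, as in 5,6-O-alkylidene ascorbic acids) should engage only the ketone carbon C1 while the dithioacetal masks C5, and gives both ketal epimers, of which the anti one is recovered in step 13 as 21 and re-equilibrated with acid.

Step 11
Reactants: 19 5,6-O-alkylidene-D-isoascorbic acid
Product: 20 2,3-bis-O-(methoxymethyl) ether of 19
Conditions: MOMCl, iPr2NEt, CH2Cl2, 0 °C → rt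
Reagents that add atoms: chloromethyl methyl ether, COCCl
Why: O-Alkylation of the two acidic enol hydroxyls (Williamson-type etherification) masks the reductone against step 12 and leaves C4–H as the only acidic site of the lactone.

Step 12
Reactants: 20 2,3-bis-O-(methoxymethyl) ether of 19
Product: 21 α-keto tert-butyl ester (dithiane of 20 replaced by C5=O)
Conditions: MeI, CaCO3, MeCN/H2O (9:1), 45 °C
Reagents that add atoms: water, O
Why: S-Methylation and hydrolysis of the sulfonium salt (dithioacetal cleavage) unmasks the α-keto ester under buffered, non-oxidising conditions that should spare the alkene, the ketal and the enol acetals.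

Step 13
Reactants: 21 α-keto tert-butyl ester
Product: 23 spiro 8,9-dioxabicyclo[4.2.1]nonane silyl ether (C4–C5 closed), via silyloxyfuran 22 (not isolated)
Conditions: tBuMe2SiOTf, Et3N, CH2Cl2, −78 → −20 °C
Reagents that add atoms: tert-butyldimethylsilyl trifluoromethanesulfonate, CC(C)(C)[Si](C)(C)OS(=O)(=O)C(F)(F)F
Why: Proposed new method: O-silylation of the lactone carbonyl and deprotonation at C4 by Et3N should give the 2-silyloxy-3,4-bis(methoxymethoxy)furan 22, whose C4 adds to the silyl-activated C5 ketone; the closest known reaction type is the intramolecular vinylogous Mukaiyama aldol addition of 2-silyloxyfurans (from butenolides with R3SiOTf/Et3N) to tethered ketones and α-keto esters, extended here to an isoascorbate-derived trioxygenated furan. The new bond closes the oxepane ring C1–O2–C3–C4–C5–C6–C7 by 7-exo-trig attack on the carbonyl and gives an 8,9-dioxabicyclo[4.2.1]nonane. C4: the ketone can reach only the furan face turned to the C1 arm, and the furan rotamer that puts the ring oxygen O4 over C3'H2 and the substituted furan carbon next to the small ketal oxygen O2 avoids allylic strain, which should give the centre that is (4S) in 28. C5: with the four-atom bridge folded towards O2 and away from the inward hydrogen on C3', the bulky silyl-bound carbonyl oxygen should point away from the bicycle and the ester take the inner position, which should give the centre that is (5R) in 28; this is the least secure element. The step needs the lactone to be silylated and deprotonated faster than the keto ester is turned into its enol silyl ether, which the aromatisation-driven acidity of C4–H and the low temperature are meant to secure, and it needs the syn ketal epimer, the anti epimer returning as 21 on work-up. β-Elimination of O2 from C3 should be avoided because the nucleophile is the neutral silyloxyfuran and not the dienolate.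

Step 14
Reactants: 23 spiro 8,9-dioxabicyclo[4.2.1]nonane silyl ether
Product: 25 spiro enediol lactone of the 2,8-dioxabicyclo[3.2.1]octane-5-carboxylic acid (C3 bears CH2OH), via deprotected dioxolane 24 (not isolated)
Conditions: CF3CO2H/H2O/CH2Cl2, 0 °C → rt
Reagents that add atoms: none
Why: Acidolysis removes the silyl ether, both enol acetals and the tert-butyl ester, and transketalisation (the C5 hydroxyl captures the C1 oxocarbenium ion formed by opening at O3') should give the thermodynamically preferred 2,8-dioxabicyclo[3.2.1]octane, which fixes C1.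

Step 15
Reactants: 25 spiro enediol lactone
Product: 27 (1S,3R,4S,5R)-1-[(3E,5S)-3,5-dimethyl-6-phenylhex-3-en-1-yl]-4-hydroxy-3-(hydroxymethyl)-2,8-dioxabicyclo[3.2.1]octane-4,5-dicarboxylic acid, via diketo lactone 26 (not isolated)
Conditions: 30% H2O2, Na2CO3, H2O/THF, 0 → 40 °C; then HCl to pH 2
Reagents that add atoms: hydrogen peroxide, OO; water, O
Why: Oxidative cleavage of the reductone through its 2,3-diketo lactone (Baeyer–Villiger-type insertion by alkaline peroxide, as in the ascorbic-to-threonic acid degradation) excises the oxalyl unit and leaves the C4 carboxyl and hydroxyl, while the isolated alkene is inert to nucleophilic peroxide.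

Step 16
Reactants: 27 hydroxymethyl diacid
Product: 28 (1S,3S,4S,5R)-1-[(3E,5S)-3,5-dimethyl-6-phenylhex-3-en-1-yl]-4-hydroxy-2,8-dioxabicyclo[3.2.1]octane-3,4,5-tricarboxylic acid
Conditions: TEMPO (cat.), NaClO2, NaOCl (cat.), MeCN/phosphate buffer pH 6.7, 35 °C
Reagents that add atoms: sodium chlorite, [Na+].[O-]Cl=O; water, O
Why: TEMPO-catalysed oxidation with chlorite as terminal oxidant (Anelli–Zhao oxidation) takes the only oxidisable alcohol, the C3 hydroxymethyl group, to the acid; the tertiary C4 hydroxyl cannot react and O2 is held in the ketal.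

**Compound list**

1 | (4R)-4-benzyl-3-propanoyl-1,3-oxazolidin-2-one | CCC(=O)N1[C@H](Cc2ccccc2)COC1=O | starting material
2 | benzyl bromide | BrCc1ccccc1 | starting material
3 | (4R)-4-benzyl-3-[(2S)-2-methyl-3-phenylpropanoyl]-1,3-oxazolidin-2-one | O=C([C@@H](C)Cc1ccccc1)N1[C@H](Cc2ccccc2)COC1=O | intermediate
4 | (2S)-2-methyl-3-phenylpropan-1-ol | OC[C@@H](C)Cc1ccccc1 | intermediate
5 | (2S)-2-methyl-3-phenylpropanal | O=C[C@@H](C)Cc1ccccc1 | intermediate
6 | prop-1-en-2-ylmagnesium bromide | CC(=C)[Mg]Br | starting material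
7 | (4S)-2,4-dimethyl-5-phenylpent-1-en-3-ol, both epimers at C3 | C=C(C)C(O)[C@@H](C)Cc1ccccc1 | intermediate
8 | triethyl orthoacetate | CC(OCC)(OCC)OCC | starting material
9 | ketene acetal: (4S)-3-[(1-ethoxyethenyl)oxy]-2,4-dimethyl-5-phenylpent-1-ene | C=C(OCC)OC(C(C)=C)[C@@H](C)Cc1ccccc1 | intermediate
10 | ethyl (4E,6S)-4,6-dimethyl-7-phenylhept-4-enoate | CCOC(=O)CC/C(C)=C/[C@@H](C)Cc1ccccc1 | intermediate
11 | (4E,6S)-N-methoxy-N,4,6-trimethyl-7-phenylhept-4-enamide | CON(C)C(=O)CC/C(C)=C/[C@@H](C)Cc1ccccc1 | intermediate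
12 | ethenylmagnesium bromide | C=C[Mg]Br | starting material
13 | (6E,8S)-6,8-dimethyl-9-phenylnona-1,6-dien-3-one | C=CC(=O)CC/C(C)=C/[C@@H](C)Cc1ccccc1 | intermediate
14 | 1,3-dithiane-2-carboxylic acid | OC(=O)C1SCCCS1 | starting material
15 | tert-butyl 1,3-dithiane-2-carboxylate | CC(C)(C)OC(=O)C1SCCCS1 | intermediate
16 | tert-butyl 2-[(6E,8S)-6,8-dimethyl-3-oxo-9-phenylnon-6-en-1-yl]-1,3-dithiane-2-carboxylate | CC(C)(C)OC(=O)C1(CCC(=O)CC/C(C)=C/[C@@H](C)Cc2ccccc2)SCCCS1 | intermediate
17 | D-isoascorbic acid, (5R)-5-[(1R)-1,2-dihydroxyethyl]-3,4-dihydroxyfuran-2(5H)-one | OC[C@@H](O)[C@H]1OC(=O)C(O)=C1O | starting material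
18 | dimethyl ketal of 16: tert-butyl 2-[(6E,8S)-3,3-dimethoxy-6,8-dimethyl-9-phenylnon-6-en-1-yl]-1,3-dithiane-2-carboxylate | CC(C)(C)OC(=O)C1(CCC(OC)(OC)CC/C(C)=C/[C@@H](C)Cc2ccccc2)SCCCS1 | intermediate
19 | 5,6-O-ketal of 17 with the ketone of 16: 1,3-dioxolane whose ketal carbon (C1) bears the side chain and the 2-(2-tert-butoxycarbonyl-1,3-dithian-2-yl)ethyl arm and whose C3 bears the 3,4-dihydroxy-5-oxo-2,5-dihydrofuran-2-yl group; both epimers at C1 | C/C(=C\[C@@H](C)Cc1ccccc1)CCC2(CCC3(C(=O)OC(C)(C)C)SCCCS3)OC[C@@H](O2)[C@H]4OC(=O)C(O)=C4O | intermediate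
20 | 2,3-bis-O-(methoxymethyl) ether of 19; both epimers at C1 | C/C(=C\[C@@H](C)Cc1ccccc1)CCC2(CCC3(C(=O)OC(C)(C)C)SCCCS3)OC[C@@H](O2)[C@H]4OC(=O)C(OCOC)=C4OCOC | intermediate
21 | α-keto tert-butyl ester: as 20 with the dithiane carbon converted into the C5 ketone; both epimers at C1 | C/C(=C\[C@@H](C)Cc1ccccc1)CCC2(CCC(=O)C(=O)OC(C)(C)C)OC[C@@H](O2)[C@H]3OC(=O)C(OCOC)=C3OCOC | intermediate
22 | 2-(tert-butyldimethylsilyloxy)-3,4-bis(methoxymethoxy)furan derived from 21 | C/C(=C\[C@@H](C)Cc1ccccc1)CCC2(CCC(=O)C(=O)OC(C)(C)C)OC[C@@H](O2)c3oc(O[Si](C)(C)C(C)(C)C)c(OCOC)c3OCOC | intermediate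
23 | key adduct: 8,9-dioxabicyclo[4.2.1]nonane (C1 ketal on O2 and O3') with the new C4–C5 bond; C5 bears OSiMe2tBu and CO2tBu; C4 is the spiro carbon of the 3,4-bis(methoxymethoxy)furan-2(5H)-one; C3, C4, C5 configured as in 28 | C/C(=C\[C@@H](C)Cc1ccccc1)CC[C@]23CC[C@@](C(=O)OC(C)(C)C)(O[Si](C)(C)C(C)(C)C)[C@@]4(OC(=O)C(OCOC)=C4OCOC)[C@@H](CO3)O2 | intermediate
24 | deprotected 23: free C5 hydroxy acid and free enediol, ketal still on O2 and O3' | C/C(=C\[C@@H](C)Cc1ccccc1)CC[C@]23CC[C@@](C(=O)O)(O)[C@@]4(OC(=O)C(O)=C4O)[C@@H](CO3)O2 | intermediate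
25 | 2,8-dioxabicyclo[3.2.1]octane-5-carboxylic acid with C3 hydroxymethyl and C4 as spiro carbon of the 3,4-dihydroxyfuran-2(5H)-one | C/C(=C\[C@@H](C)Cc1ccccc1)CC[C@@]23CC[C@@](C(=O)O)(O2)[C@@]4(OC(=O)C(O)=C4O)[C@@H](CO)O3 | intermediate
26 | 2,3-diketo lactone from 25 | C/C(=C\[C@@H](C)Cc1ccccc1)CC[C@@]23CC[C@@](C(=O)O)(O2)[C@@]4(OC(=O)C(=O)C4=O)[C@@H](CO)O3 | intermediate
27 | (1S,3R,4S,5R)-1-[(3E,5S)-3,5-dimethyl-6-phenylhex-3-en-1-yl]-4-hydroxy-3-(hydroxymethyl)-2,8-dioxabicyclo[3.2.1]octane-4,5-dicarboxylic acid | C/C(=C\[C@@H](C)Cc1ccccc1)CC[C@@]23CC[C@@](C(=O)O)(O2)[C@](O)(C(=O)O)[C@@H](CO)O3 | intermediate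
28 | (1S,3S,4S,5R)-1-[(3E,5S)-3,5-dimethyl-6-phenylhex-3-en-1-yl]-4-hydroxy-2,8-dioxabicyclo[3.2.1]octane-3,4,5-tricarboxylic acid | C/C(=C\[C@@H](C)Cc1ccccc1)CC[C@@]12CC[C@@](C(=O)O)(O1)[C@](O)(C(=O)O)[C@@H](C(=O)O)O2 | target

**Count and risks**

Total steps: 16. Longest linear sequence: 15 (steps 1–7 and 9–16; step 8 is a one-step branch).

Steps most likely to fail:

1. Step 13 (proposed new method). What may go wrong: enol silylation of the keto ester outrunning silyloxyfuran formation; ionisation at the C3–O2 bond of the electron-rich furan; attack on the wrong face of the ketone. Fallback by known chemistry, setting out from 16 and coming back at 28: ketalisation of the C1 ketone with ethane-1,2-diol (TsOH, benzene, reflux) gives dioxolane F1; MeI/CaCO3 in aqueous MeCN unmasks keto ester F2; di-tert-butyl D-tartrate and 2,2-dimethoxypropane give acetonide F3, whose lithium enolate (LiN(iPr)2, THF, −78 °C) adds intermolecularly to the ketone of F2 anti to the neighbouring ester (aldol addition of a tartrate acetonide enolate, C3 retained from the tartrate) to give aldol adduct F4; CF3CO2H/H2O then removes the acetonide, the dioxolane and the three tert-butyl esters, and the keto triol closes to 28.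

2. Step 14. What may go wrong: the ketal staying on the 5,6-diol as the five-membered dioxolane, or lactonisation of the freed C3' hydroxyl with the C5 acid. Fallback setting out from 23 and coming back at 28: 80% aqueous acetic acid hydrolyses the dioxolane and the two enol acetals but should leave the silyl ether and the tert-butyl ester, giving keto diol F5; H2O2/NaHCO3 cleaves the reductone to hydroxy acid F6; TEMPO/NaClO2 oxidises the primary alcohol in preference to the secondary one to give diacid F7; CF3CO2H/H2O then removes the silyl and tert-butyl groups and, with no C3' hydroxyl left, the C1 ketone can only ketalise with O2 and O8 to give 28.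

3. Step 10. What may go wrong: incomplete ketal exchange because the polar enediol lactone and the lipophilic ketal share no good solvent, or acid-induced loss of the tert-butyl ester during prolonged heating. Fallback setting out from 17 and coming back at 20: acetone with catalytic CH3COCl gives 5,6-O-isopropylidene-D-isoascorbic acid F8; MOMCl/iPr2NEt gives the CH2Cl2-soluble bis(methoxymethyl) ether F9; ketal exchange between F9 and dimethyl ketal 18 (made from 16 as in step 10) with catalytic camphorsulfonic acid, 2,2-dimethoxypropane being distilled off, gives 20.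

Further compounds
F1 | step 13 | tert-butyl 2-{2-[2-((3E,5S)-3,5-dimethyl-6-phenylhex-3-en-1-yl)-1,3-dioxolan-2-yl]ethyl}-1,3-dithiane-2-carboxylate | CC(C)(C)OC(=O)C1(CCC2(CC/C(C)=C/[C@@H](C)Cc3ccccc3)OCCO2)SCCCS1
F2 | step 13 | tert-butyl 4-[2-((3E,5S)-3,5-dimethyl-6-phenylhex-3-en-1-yl)-1,3-dioxolan-2-yl]-2-oxobutanoate | CC(C)(C)OC(=O)C(=O)CCC1(CC/C(C)=C/[C@@H](C)Cc2ccccc2)OCCO1
F3 | step 13 | di-tert-butyl (4S,5S)-2,2-dimethyl-1,3-dioxolane-4,5-dicarboxylate | CC1(C)O[C@H](C(=O)OC(C)(C)C)[C@@H](C(=O)OC(C)(C)C)O1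
F4 | step 13 | aldol adduct: acetonide of the tri-tert-butyl ester with C4–C5 formed, free C5 hydroxyl and C1 as ethylene ketal, C3, C4, C5 as in 28 | CC(C)(C)OC(=O)[C@@](O)(CCC1(CC/C(C)=C/[C@@H](C)Cc2ccccc2)OCCO1)[C@@]3(C(=O)OC(C)(C)C)OC(C)(C)O[C@@H]3C(=O)OC(C)(C)C
F5 | step 14 | keto diol: C1 ketone, free C3 and C3' hydroxyls, free enediol lactone, C5 silyl ether and tert-butyl ester | C/C(=C\[C@@H](C)Cc1ccccc1)CCC(=O)CC[C@@](C(=O)OC(C)(C)C)(O[Si](C)(C)C(C)(C)C)[C@@]2(OC(=O)C(O)=C2O)[C@@H](CO)O
F6 | step 14 | hydroxy acid from F5 after reductone cleavage (C4 hydroxyl and C4 carboxyl) | C/C(=C\[C@@H](C)Cc1ccccc1)CCC(=O)CC[C@@](C(=O)OC(C)(C)C)(O[Si](C)(C)C(C)(C)C)[C@](O)(C(=O)O)[C@@H](CO)O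
F7 | step 14 | diacid from F6 after oxidation of C3' | C/C(=C\[C@@H](C)Cc1ccccc1)CCC(=O)CC[C@@](C(=O)OC(C)(C)C)(O[Si](C)(C)C(C)(C)C)[C@](O)(C(=O)O)[C@@H](C(=O)O)O
F8 | step 10 | 5,6-O-isopropylidene-D-isoascorbic acid | CC1(C)OC[C@@H](O1)[C@H]2OC(=O)C(O)=C2O
F9 | step 10 | 5,6-O-isopropylidene-2,3-bis-O-(methoxymethyl)-D-isoascorbic acid | CC1(C)OC[C@@H](O1)[C@H]2OC(=O)C(OCOC)=C2OCOC
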